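Ring B of the 20-membered bis(bibenzyl) carries only the ether oxygen to ring A (at C1) and the ethylene carbon to ring C (at C3), with C2–H between them, and the route cuts both of these ring B bonds. They are made in one flask: 2-(trimethylsilyl)-1,3-phenylene bis(triflate) releases two arynes in succession, the first taking up the ring A phenoxide, the second the copper acetylide of the ring C alkyne. The precursors are a vanillin/isovanillin-derived bibenzyl with free ring A phenol and MOM-masked ring D phenol, the silyl bis(triflate), and 1-bromo-4-ethynylbenzene. Alkyne saturation, MOM removal, Ullmann closure of the ring D–O–ring C ether and demethylation complete the route.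

Key step: step 8

Remark: no stereocentre occurs in the target or in any intermediate; the two C=C bonds formed on the way are reduced, so their geometry is immaterial.

Step 1
Reactants: 1 isovanillin (3-hydroxy-4-methoxybenzaldehyde)
Product: 2 4-methoxy-3-(methoxymethoxy)benzaldehyde
Conditions: MOMCl, iPr2NEt, CH2Cl2, 0 °C to rt
Reagents that add atoms: chloromethyl methyl ether, COCCl
Why: O-alkylation of the phenol by the α-chloro ether under amine base (MOM protection) masks the ring D oxygen with a group that tolerates base, fluoride, ylides and hydrogenation.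

Step 2
Reactants: 3 [4-(benzyloxy)-3-methoxyphenyl]methanol
Product: 4 [4-(benzyloxy)-3-methoxybenzyl]triphenylphosphonium bromide
Conditions: PPh3·HBr, MeCN, reflux
Reagents that add atoms: triphenylphosphine hydrobromide, c1ccc(cc1)[PH+](c1ccccc1)c1ccccc1.[Br-]
Why: the electron-rich benzylic alcohol ionises under the mild acid and is captured by the phosphine (SN1-type phosphonium salt formation), so no separate benzylic halide is needed.

Step 3
Reactants: 4 [4-(benzyloxy)-3-methoxybenzyl]triphenylphosphonium bromide; 2 4-methoxy-3-(methoxymethoxy)benzaldehyde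
Product: 6 1-(benzyloxy)-2-methoxy-4-{2-[4-methoxy-3-(methoxymethoxy)phenyl]ethenyl}benzene (E/Z mixture), via benzylic ylide 5 (not isolated)
Conditions: t-BuOK, THF, 0 °C to rt
Reagents that add atoms: none
Why: Wittig olefination of the non-enolisable aldehyde by the semi-stabilised ylide 5 joins rings A and D, and the E/Z mixture is acceptable because the double bond is hydrogenated next.

Step 4
Reactants: 6 1-(benzyloxy)-2-methoxy-4-{2-[4-methoxy-3-(methoxymethoxy)phenyl]ethenyl}benzene
Product: 7 2-methoxy-4-{2-[4-methoxy-3-(methoxymethoxy)phenyl]ethyl}phenol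
Conditions: H2 (1 atm), 10% Pd/C, EtOAc, rt
Reagents that add atoms: none
Why: catalytic hydrogenation saturates the stilbene and hydrogenolyses the benzyl ether in one operation, while the MOM acetal and the methyl ethers are inert under neutral conditions.

Step 5
Reactants: 8 2-bromoresorcinol (2-bromobenzene-1,3-diol)
Product: 9 2-bromo-1,3-bis(trimethylsilyloxy)benzene
Conditions: HMDS, THF, reflux
Reagents that add atoms: hexamethyldisilazane, C[Si](C)(C)N[Si](C)(C)C
Why: O-silylation of both phenols by the silazane, with ammonia as the only by-product, sets up the silyl migration.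

Step 6
Reactants: 9 2-bromo-1,3-bis(trimethylsilyloxy)benzene
Product: 11 2-(trimethylsilyl)benzene-1,3-diol, via lithium silylphenolate 10 (not isolated)
Conditions: n-BuLi, THF, −78 °C to rt; then aq. NH4Cl, rt
Reagents that add atoms: none
Why: bromine–lithium exchange is followed by an anionic 1,3-O→C silyl shift (retro-Brook rearrangement) driven by formation of phenolate 10, and the labile remaining aryl silyl ether is hydrolysed on mild aqueous work-up.

Step 7
Reactants: 11 2-(trimethylsilyl)benzene-1,3-diol
Product: 12 2-(trimethylsilyl)-1,3-phenylene bis(trifluoromethanesulfonate)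
Conditions: Tf2O, pyridine, CH2Cl2, 0 °C to rt
Reagents that add atoms: trifluoromethanesulfonic anhydride, O=S(=O)(OS(=O)(=O)C(F)(F)F)C(F)(F)F
Why: O-sulfonylation of both phenols with Tf2O and pyridine is the standard last step for o-silylaryl triflate aryne precursors, and no fluoride or strong base is present to trigger elimination.

Step 8
Reactants: 7 2-methoxy-4-{2-[4-methoxy-3-(methoxymethoxy)phenyl]ethyl}phenol; 12 2-(trimethylsilyl)-1,3-phenylene bis(trifluoromethanesulfonate); 13 1-bromo-4-ethynylbenzene
Product: 17 1-{3-[(4-bromophenyl)ethynyl]phenoxy}-2-methoxy-4-{2-[4-methoxy-3-(methoxymethoxy)phenyl]ethyl}benzene, via copper acetylide 14 (not isolated), via 3-(triflyloxy)benzyne 15 (not isolated), via 3-(aryloxy)benzyne 16 (not isolated)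
Conditions: CsF (5 equiv), CuI (20 mol%), MeCN/toluene 1:1, rt to 50 °C, Ar; 7 (1.0 equiv), 13 (3 equiv), 12 (1.5 equiv) added slowly
Reagents that add atoms: none
Why: Proposed new method: fluoride removes the silyl group of 12 and one triflate departs to give 15; the caesium phenoxide of 7 adds to the aryne carbon meta to the triflate, because the carbanion then develops beside the σ-withdrawing oxygen, and this carbanion expels the second triflate to give 16, which is carbocuprated by copper acetylide 14 with carbon again entering meta to oxygen before the arylcopper at C2 is protonated by 13 or 7. The closest known reaction types are the domino 1,3-difunctionalisation of 2-silyl-1,3-bis(triflyloxy)arenes by heteroatom nucleophiles, the CsF-mediated O-arylation of phenols by arynes and the CuI-catalysed hydroalkynylation of arynes by terminal alkynes, whose union with two different nucleophiles in one flask has not been shown. No ring is closed and no stereocentre is created. The step needs regiocontrol at both arynes, which the oxygen substituent next to each triple bond (triflate in 15, aryloxy in 16) supplies, provided that the phenoxide adds first; that order is expected since the hard phenoxide gains most from the strongly polarised aryne 15, while an acetylide-first adduct would be an arylcopper prone to protonation instead of triflate loss. It also needs hetero- over double homo-addition, which the substrate does not secure and which is steered by 7 as the limiting partner, excess 13, CsF as the only base (low free phenoxide) and slow addition of 12.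

Step 9
Reactants: 17 1-{3-[(4-bromophenyl)ethynyl]phenoxy}-2-methoxy-4-{2-[4-methoxy-3-(methoxymethoxy)phenyl]ethyl}benzene
Product: 19 1-{3-[2-(4-bromophenyl)ethyl]phenoxy}-2-methoxy-4-{2-[4-methoxy-3-(methoxymethoxy)phenyl]ethyl}benzene, via cis-stilbene 18 (not isolated)
Conditions: TsNHNH2 (excess), NaOAc, DME/H2O, reflux
Reagents that add atoms: none
Why: diimide released from the sulfonyl hydrazide transfers hydrogen by concerted syn addition to the alkyne and then to alkene 18 (diimide reduction), leaving the aryl C–Br bond, the buffered MOM acetal and the ethers untouched.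

Step 10
Reactants: 19 1-{3-[2-(4-bromophenyl)ethyl]phenoxy}-2-methoxy-4-{2-[4-methoxy-3-(methoxymethoxy)phenyl]ethyl}benzene
Product: 20 5-[2-(4-{3-[2-(4-bromophenyl)ethyl]phenoxy}-3-methoxyphenyl)ethyl]-2-methoxyphenol
Conditions: 3 M HCl, MeOH/THF, 50 °C
Reagents that add atoms: none
Why: acid-catalysed transacetalisation to methanol removes the MOM group and frees the ring D phenol, while the aryl methyl ethers, the diaryl ether and the aryl bromide are stable.

Step 11
Reactants: 20 5-[2-(4-{3-[2-(4-bromophenyl)ethyl]phenoxy}-3-methoxyphenyl)ethyl]-2-methoxyphenol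
Product: 21 di-O-methyl ether of the target (20-membered macrocycle, OMe on ring A and on ring D)
Conditions: CuI (30 mol%), N,N-dimethylglycine, Cs2CO3, 1,4-dioxane, 100 °C, 2 mM, slow addition
Reagents that add atoms: none
Why: ligand-accelerated Ullmann diaryl ether coupling, run intramolecularly at high dilution, joins the ring D phenoxide to the ring C bromide and closes the 20-membered ring, whose two flexible CH2CH2 tethers let the ends meet without strain.

Step 12
Reactants: 21 di-O-methyl ether of the target
Product: 22 CNP0329842.0 (target; free OH on ring A ortho to the ring B ether and on ring D ortho to the ring C ether)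
Conditions: BBr3 (excess), CH2Cl2, −78 °C to rt; then H2O
Reagents that add atoms: none
Why: Lewis acid demethylation by BBr3 (O-complexation, then bromide attack at methyl) cleaves both aryl methyl ethers, while the diaryl ether bonds lack an sp3 carbon for that attack and survive.

Compound list
1 | isovanillin (3-hydroxy-4-methoxybenzaldehyde) | COc1ccc(C=O)cc1O | starting material
2 | 4-methoxy-3-(methoxymethoxy)benzaldehyde | COCOc1cc(C=O)ccc1OC | intermediate
3 | [4-(benzyloxy)-3-methoxyphenyl]methanol | COc1cc(CO)ccc1OCc1ccccc1 | starting material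
4 | [4-(benzyloxy)-3-methoxybenzyl]triphenylphosphonium bromide | COc1cc(C[P+](c2ccccc2)(c2ccccc2)c2ccccc2)ccc1OCc1ccccc1.[Br-] | intermediate
5 | [4-(benzyloxy)-3-methoxybenzylidene]triphenylphosphorane (ylide, formed in the flask) | COc1cc(C=P(c2ccccc2)(c2ccccc2)c2ccccc2)ccc1OCc1ccccc1 | intermediate
6 | 1-(benzyloxy)-2-methoxy-4-{2-[4-methoxy-3-(methoxymethoxy)phenyl]ethenyl}benzene, E/Z mixture | COc1cc(C=Cc2ccc(OC)c(OCOC)c2)ccc1OCc1ccccc1 | intermediate
7 | 2-methoxy-4-{2-[4-methoxy-3-(methoxymethoxy)phenyl]ethyl}phenol | COc1cc(CCc2ccc(OC)c(OCOC)c2)ccc1O | intermediate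
8 | 2-bromoresorcinol (2-bromobenzene-1,3-diol) | Oc1cccc(O)c1Br | starting material
9 | 2-bromo-1,3-bis(trimethylsilyloxy)benzene | C[Si](C)(C)Oc1cccc(O[Si](C)(C)C)c1Br | intermediate
10 | lithium 2-(trimethylsilyl)-3-(trimethylsilyloxy)phenolate (formed in the flask) | [Li+].[O-]c1cccc(O[Si](C)(C)C)c1[Si](C)(C)C | intermediate
11 | 2-(trimethylsilyl)benzene-1,3-diol | C[Si](C)(C)c1c(O)cccc1O | intermediate
12 | 2-(trimethylsilyl)-1,3-phenylene bis(trifluoromethanesulfonate) | C[Si](C)(C)c1c(OS(=O)(=O)C(F)(F)F)cccc1OS(=O)(=O)C(F)(F)F | intermediate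
13 | 1-bromo-4-ethynylbenzene | C#Cc1ccc(Br)cc1 | starting material
14 | [(4-bromophenyl)ethynyl]copper (copper acetylide of 13, formed in the flask) | Brc1ccc(cc1)C#C[Cu] | intermediate
15 | 3-(trifluoromethanesulfonyloxy)benzyne (formed in the flask) | O=S(=O)(OC1=CC=CC#C1)C(F)(F)F | intermediate
16 | 3-(aryloxy)benzyne: 1-(2,3-didehydrophenoxy)-2-methoxy-4-{2-[4-methoxy-3-(methoxymethoxy)phenyl]ethyl}benzene (formed in the flask) | COc1cc(CCc2ccc(OC)c(OCOC)c2)ccc1OC1=CC=CC#C1 | intermediate
17 | 1-{3-[(4-bromophenyl)ethynyl]phenoxy}-2-methoxy-4-{2-[4-methoxy-3-(methoxymethoxy)phenyl]ethyl}benzene | COc1cc(CCc2ccc(OC)c(OCOC)c2)ccc1Oc1cccc(c1)C#Cc1ccc(Br)cc1 | intermediate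
18 | 1-{3-[(Z)-2-(4-bromophenyl)ethenyl]phenoxy}-2-methoxy-4-{2-[4-methoxy-3-(methoxymethoxy)phenyl]ethyl}benzene (formed in the flask) | COc1cc(CCc2ccc(OC)c(OCOC)c2)ccc1Oc1cccc(c1)/C=C\c1ccc(Br)cc1 | intermediate
19 | 1-{3-[2-(4-bromophenyl)ethyl]phenoxy}-2-methoxy-4-{2-[4-methoxy-3-(methoxymethoxy)phenyl]ethyl}benzene | COc1cc(CCc2ccc(OC)c(OCOC)c2)ccc1Oc1cccc(c1)CCc1ccc(Br)cc1 | intermediate
20 | 5-[2-(4-{3-[2-(4-bromophenyl)ethyl]phenoxy}-3-methoxyphenyl)ethyl]-2-methoxyphenol | COc1cc(CCc2ccc(OC)c(O)c2)ccc1Oc1cccc(c1)CCc1ccc(Br)cc1 | intermediate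
21 | di-O-methyl ether of the target (20-membered macrocycle, achiral) | COc1cc2ccc1Oc1cccc(c1)CCc1ccc(cc1)Oc1cc(ccc1OC)CC2 | intermediate
22 | CNP0329842.0 (achiral macrocyclic bis(bibenzyl) diphenol) | Oc1cc2ccc1Oc1cccc(c1)CCc1ccc(cc1)Oc1cc(ccc1O)CC2 | target

Total step count: 12. Longest linear sequence: 8 steps (for example steps 1, 3, 4, 8, 9, 10, 11, 12).

Steps most likely to fail

Step 8 (new method). Both arynes may take up the same nucleophile, or the first adduct may be protonated before the second triflate leaves, so that material is diverted from the hetero-coupled product. The fallback uses known chemistry and sets out from 7. Chan–Lam–Evans O-arylation with (3-iodophenyl)boronic acid (Cu(OAc)2, pyridine, 4 Å MS, CH2Cl2, air, rt) should give 1-(3-iodophenoxy)-2-methoxy-4-{2-[4-methoxy-3-(methoxymethoxy)phenyl]ethyl}benzene F1. Sonogashira coupling of its C–I bond with 13 (Pd(PPh3)2Cl2, CuI, Et3N, THF, rt), at a temperature where the C–Br bond of 13 does not undergo oxidative addition, comes back to the route at 17.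

Step 11. Intermolecular etherification may outrun ring closure, and slow oxidative addition of the unactivated bromide at 100 °C may let reductive loss of bromine compete. The fallback sets out from 20. Miyaura borylation (B2pin2, Pd(dppf)Cl2, KOAc, 1,4-dioxane, 80 °C) should give 2-methoxy-5-{2-[3-methoxy-4-(3-{2-[4-(4,4,5,5-tetramethyl-1,3,2-dioxaborolan-2-yl)phenyl]ethyl}phenoxy)phenyl]ethyl}phenol F2. Oxidative cleavage of the pinacol ester (NaIO4, NH4OAc, acetone/H2O, rt) should give [4-(2-{3-[4-(2-(3-hydroxy-4-methoxyphenyl)ethyl)-2-methoxyphenoxy]phenyl}ethyl)phenyl]boronic acid F3. Chan–Lam–Evans macrocyclisation at room temperature (Cu(OAc)2, Et3N, 4 Å MS, CH2Cl2, air, high dilution) comes back to the route at 21.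

Step 9. Reduction may stall at the stilbene stage, because diimide disproportionates faster than it adds to the conjugated diaryl alkene. The fallback sets out from 17: catalytic hydrogenation over sulfided 5% Pt/C (H2, 1 atm, EtOAc, rt), a catalyst that saturates C≡C and C=C bonds without hydrogenolysis of aryl C–Br bonds, leads directly to 19; no new compound arises (F0).

Further compounds
F1 | step 8 | 1-(3-iodophenoxy)-2-methoxy-4-{2-[4-methoxy-3-(methoxymethoxy)phenyl]ethyl}benzene | COc1cc(CCc2ccc(OC)c(OCOC)c2)ccc1Oc1cccc(I)c1
F2 | step 11 | 2-methoxy-5-{2-[3-methoxy-4-(3-{2-[4-(4,4,5,5-tetramethyl-1,3,2-dioxaborolan-2-yl)phenyl]ethyl}phenoxy)phenyl]ethyl}phenol | COc1cc(CCc2ccc(OC)c(O)c2)ccc1Oc1cccc(c1)CCc1ccc(cc1)B1OC(C)(C)C(C)(C)O1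
F3 | step 11 | [4-(2-{3-[4-(2-(3-hydroxy-4-methoxyphenyl)ethyl)-2-methoxyphenoxy]phenyl}ethyl)phenyl]boronic acid | COc1cc(CCc2ccc(OC)c(O)c2)ccc1Oc1cccc(c1)CCc1ccc(cc1)B(O)O
F0 | step 9 | none | none
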